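**Conventions.** Locants C1–C50 are those of the macrolide (C1 = lactone carbonyl, O41 = lactone oxygen). TBS = tert-butyldimethylsilyl, TBDPS = tert-butyldiphenylsilyl, PMB = 4-methoxybenzyl, Piv = 2,2-dimethylpropanoyl. Where a name carries no descriptor, each stereocentre has the spatial arrangement it has in the target, as written in the SMILES of the compound list.

## Analysis of the target

The target is a single 42-membered lactone (C1–C41 and O41) whose ester is a (2Z,4Z)-4-methyl-2,4-dienoate closed onto the C41 carbinol, with a nine-carbon side chain (C42–C50) on C41. It has fifteen stereocentres in four groups that are too far apart to control one another. These are an all-anti 1,3-hexol at C7, C9, C11, C13, C15 and C17; the C17–C18–C19 triad (methyl anti to O17, syn to O19) next to the (20Z) trisubstituted alkene; three isolated carbinols at C23, C27 and C31, each separated by three methylenes; and the syn,syn triad C41–C42–C43 with the remote C49 carbinol. A second Z alkene lies at C38=C39, two carbons from C41. The sensitive groups are the (2Z,4Z)-dienoate, which isomerises when the carboxyl is activated by nucleophilic catalysts, the O41 ester next to the free O43 (acyl migration), the C19 allylic alcohol and twelve free hydroxyls that must be released together under mild conditions. The difficulty lies in absolute control of each isolated region, in telling O41 apart from eleven other secondary oxygens, in two trisubstituted Z alkenes of the same pattern (C4=C5 and C20=C21) and in closing a very large ring without touching the diene geometry. The strategy rests on the string C39–C40–C41–C42–C43 with O43. O41, the C42 methyl and O43 are mutually syn and C39 is a Z-alkene carbon, so bonding O43 to C39 folds the string into a 2,3-cis-2-alkyl-3-methyl-2,3-dihydropyran-4-one. This six-membered ring is not in the target; it sets the triad and later opens into the C38=C39 alkene.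

## Retrosynthetic reasoning

**Silyl ethers.** Target 81 is traced to the fully silylated macrolactone 80. All twelve hydroxyls are masked as silyl ethers so that one fluoride treatment, neutral towards the dienoate and the O41 ester, ends the synthesis.

**C1–O41.** The lactone bond of 80 is cut to give seco acid 78. It is the only ester and the only ring bond whose formation creates no stereocentre. The forward reaction must acylate the hindered C41 hydroxyl, the only free one, without isomerising the dienoate; 78 comes from 76 by removal of the single PMB ether (77) and saponification.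

**C19–C20.** Alcohol 75 is cut between the allylic carbinol and the alkene into alkenyl iodide 72 and aldehyde 63, two halves of similar size. In 63 the C18 methyl and the C17 silyloxy group are anti, so Felkin–Anh and 1,3-anti induction both favour the required C19 configuration. The forward step must transfer the alkenyl group with retention of its Z geometry.

**C2=C3 and C4=C5.** Dienoate 61, the precursor of 63, is cut at C2=C3 into enal 58 and phosphonoacetate 59. Enal 58 is traced through allylic alcohol 57 to enoate 56, which is cut at C4=C5 into aldehyde 53 and phosphonopropanoate 54. Both alkenes then come from Z-selective Horner–Wadsworth–Emmons reactions of bis(trifluoroethyl) phosphonates: the first places the ester carbon C3 cis to C6, the second places C1 cis to C4. The dienoate is thus built on the smaller fragment, before the union, and without organotin reagents.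

**C20=C21.** Iodide 72 is traced to aldehyde 68 and phosphonium salt 69. Here C20 must become a carbon nucleophile and not an ester, so the alkene is made with an α-iodo ylide, which places iodine cis to C22.

**C38=C39.** Alkene 65, the precursor of 68, is cut into lactol 19 and the ylide 64 of phosphonium salt 37. A non-stabilised ylide gives the Z alkene, and opening the lactol releases O43 while O41 stays a PMB ether, which is how O41 is distinguished from all other oxygens.

**The temporary ring.** Lactol 19 is traced through PMB ether 18 and axial alcohol 17 to ketone 16 and enone 15. The ring holds C42 and C43 cis and directs a bulky hydride to C41 from the equatorial side.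

**C42–C43 and O43–C39 (key).** Enone 15 is cut by a hetero-Diels–Alder disconnection into aldehyde 8 and diene 13. One catalytic step forms both bonds and sets C42 and C43; the C49 centre is too remote to matter.

**Aldehyde and diene.** Aldehyde 8 comes from epoxide 2 and bromide 1; C49 is bought. Its hydroxyl is carried as a TBDPS ether, because a TBS ether would be at risk in acidic methanol (step 8) and aqueous acid (step 11). Diene 13 comes from enone 12, made from 9 and 10.

**C21–C38.** Salt 37 is traced to alcohol 33 and to bis-dithiane 31, which is cut at C24–C25, C25–C26, C28–C29 and C29–C30 into silyl dithiane 20 (used twice), epoxide 24 and epoxide 29. Each carbinol is bought as an epoxide, and the dithiane carbons become the methylenes C25 and C29.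

**Common epoxide.** Epoxide 24 comes from 20, 21 and 22. Its carbons are C21–C28 of one half and, with the same configurations, C5–C12 of the other, so one compound feeds both.

**C5–C19 polyol.** Aldehyde 53 is traced to heptakis-silyl ether 51, pentaol 50 and triketone 49, then to tris-dithiane 48, which is cut at C12–C13 and C13–C14 into 24, 1,3-dithiane 44 and epoxide 43. Epoxide 43 comes from dithiane 41 (from ester 38) and 26. C7, C11, C15 and C18 are bought, and C9, C13 and C17 are set together by hydroxyl-directed anti reduction.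

## Alternatives that were turned down

**Alternative 1:** The C20=C21 bond is cut, and the two halves are joined through a silicon tether between O19 and O23. In the forward key step, the mixed diisopropylsilylene acetal A1 undergoes ring-closing metathesis with the second-generation Hoveyda–Grubbs catalyst RuCl2(H2IMes)(=CH-C6H4-2-OiPr), which gives the dioxasilacyclooctene A2 with loss of ethylene. In its favour, the eight-membered ring can only hold a cis alkene, so the Z geometry is certain, and C19 is already set before the union. On both points it is stronger than the chosen route, where the geometry depends on an iodo-olefination and C19 on a substrate-controlled addition. Against it, two hindered secondary alcohols must be silylated in sequence on one silicon without forming the symmetrical acetals. Closure of an eight-membered ring through a 1,1-disubstituted alkene is slow and competes with oligomerisation. Cleavage of the tether then frees O19 and O23 together, so both must be protected again. It also leaves the C41–C43 triad and the C38=C39 alkene unsolved. The chosen strategy offers, in its place, one catalytic step that sets two stereocentres, prepares the third and supplies the Z alkene, at a cost of no tether steps.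

**Alternative 2:** The C1–O41 bond is cut, and the dienoate is held beforehand in an eight-membered lactone on O7. In the forward key step, the free C41 hydroxyl of A3 attacks C1 under catalytic Ti(OiPr)4 (tetravalent titanium) or NaN(SiMe3)2 at high dilution and releases O7, which gives the 42-membered lactone A4. In its favour, both double bonds are locked cis in the small ring, and no activating agent that could isomerise the diene is needed. This is stronger than the macrolactonisation used here. Against it, the attacking hydroxyl is hindered and more than thirty atoms from the carbonyl, so intermolecular transesterification competes. A strong base can deconjugate the dienoate, the liberated C7 alkoxide can return, and the strained dienolide must survive every fragment union. The chosen strategy offers an ordinary seco acid with the dienoate made late on a small fragment, and it addresses the side-chain triad, which this alternative does not.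

**Alternative 3:** The polyol core is cut at C8–C9 and C15–C16 in two directions. In the forward key step, diol A5 reacts at both primary carbinols with allyl acetate under the cyclometalated trivalent iridium catalyst made from [Ir(cod)Cl]2, BINAP, 4-chloro-3-nitrobenzoic acid and Cs2CO3, which gives the C2-symmetric diol A6. In its favour, it uses the local C2 axis through C12, needs no aldehyde oxidation state and sets C9 and C15 under catalyst control in one step. For the polyol alone it is shorter than the dithiane route used here. Against it, the two ends of A6 are identical, while the target needs C5–C6 at one end and the C18 methyl and C19 at the other, so a statistical desymmetrisation follows. The remaining carbinols C7 and C17 still have to be added, and nothing is gained for C20=C21, C38=C39 or C41–C43. The chosen strategy builds the polyol from fragments whose ends differ from the start and places the risk in the side-chain ring.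

Key step: step 7

**Assumptions.** (1) The chromium catalyst from (1S,2R)-cis-1-amino-2-indanol is assumed to expose the Si face of aldehyde 8, which gives 43R; if the sense is the opposite, the (1R,2S) catalyst is used without other change. (2) Compounds 20, 21, 22, 25, 26, 54, 59 and 69 are taken as purchasable.

## Steps

Step 1
Reactants: 1 5-bromopent-1-ene; 2 (R)-2-methyloxirane
Product: 4 (R)-oct-7-en-2-ol, via pent-4-enylmagnesium bromide 3 (not isolated)
Conditions: Mg, THF, 40 °C; then CuI (10 mol%), 2, −30 to 0 °C; aq. NH4Cl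
Reagents that add atoms: none
Why: Copper-catalysed Grignard opening of a terminal epoxide takes place at the unsubstituted carbon, so C49 comes unchanged from the chiral pool.

Step 2
Reactants: 4 (R)-oct-7-en-2-ol
Product: 5 (R)-tert-butyl(oct-7-en-2-yloxy)diphenylsilane
Conditions: t-BuPh2SiCl, imidazole, DMF, rt
Reagents that add atoms: tert-butyl(chloro)diphenylsilane CC(C)(C)[Si](Cl)(c1ccccc1)c1ccccc1
Why: Standard silylation of a secondary alcohol; the diphenylsilyl ether is chosen because it should survive the acidic steps 7, 8 and 11.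

Step 3
Reactants: 5 (R)-tert-butyl(oct-7-en-2-yloxy)diphenylsilane
Product: 7 (R)-7-(tert-butyldiphenylsilyloxy)octan-1-ol, via B-alkyl-9-borabicyclononane 6 (not isolated)
Conditions: 9-borabicyclo[3.3.1]nonane, THF, 0 °C to rt; then NaOH, H2O2, 0 °C to rt
Reagents that add atoms: hydrogen peroxide OO
Why: Anti-Markovnikov hydroboration–oxidation of the terminal alkene gives the primary alcohol with all eight carbons retained.

Step 4
Reactants: 7 (R)-7-(tert-butyldiphenylsilyloxy)octan-1-ol
Product: 8 (R)-7-(tert-butyldiphenylsilyloxy)octanal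
Conditions: Dess–Martin periodinane, NaHCO3, CH2Cl2, 0 °C to rt
Reagents that add atoms: none
Why: Mild periodinane oxidation stops at the aldehyde and leaves the silyl ether untouched.

Step 5
Reactants: 9 propanoyl chloride; 10 methoxyethene
Product: 12 (E)-1-methoxypent-1-en-3-one, via 1-chloro-1-methoxypentan-3-one 11 (not isolated)
Conditions: 10 (excess), −10 °C to rt; then Et3N, Et2O, 0 °C to rt; distillation
Reagents that add atoms: none
Why: Electrophilic acylation of the enol ether gives the β-chloro ether, and base-induced loss of HCl gives the conjugated E vinylogous ester.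

Step 6
Reactants: 12 (E)-1-methoxypent-1-en-3-one
Product: 13 (1E,3Z)-1-methoxy-3-(trimethylsilyloxy)penta-1,3-diene
Conditions: Me3SiOSO2CF3, Et3N, Et2O, 0 °C; distillation
Reagents that add atoms: trimethylsilyl trifluoromethanesulfonate C[Si](C)(C)OS(=O)(=O)C(F)(F)F
Why: Soft enolisation of the ethyl ketone with silyl triflate and amine should favour the Z silyl enol ether, which fixes the diene geometry needed for the cis ring.

Step 7
Reactants: 8 (R)-7-(tert-butyldiphenylsilyloxy)octanal; 13 (1E,3Z)-1-methoxy-3-(trimethylsilyloxy)penta-1,3-diene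
Product: 15 (2R,3S)-2-[(6R)-6-(tert-butyldiphenylsilyloxy)heptyl]-3-methyl-2,3-dihydro-4H-pyran-4-one, via silyl enol ether cycloadduct 14 (not isolated)
Conditions: CrCl(L) (3 mol%; trivalent chromium, L = O,N,O-dianion of the Schiff base of (1S,2R)-cis-1-amino-2-indanol and 3-(1-adamantyl)-2-hydroxy-5-methylbenzaldehyde), 4 Å molecular sieves, acetone (minimal), rt; then CF3CO2H, CH2Cl2, 0 °C
Reagents that add atoms: none
Why: The chromium centre binds the aldehyde oxygen anti to the alkyl chain and the diene adds through a concerted, asynchronous [4+2] transition state; the closest known reaction type is the chromium Schiff-base-catalysed hetero-Diels–Alder reaction of unactivated aliphatic aldehydes with 1-alkoxy-3-silyloxy dienes. The six-membered oxacycle closes by intermolecular cycloaddition, which forms C42–C43 and O43–C39 in one event. C43 is set by the catalyst, whose ligand leaves one aldehyde face open (the Si face is assumed for this ligand). C42 follows from C43 through the endo transition state: in the (3Z) silyl enol ether the methyl is an outside substituent, so endo approach of the chain places chain and methyl cis. The step needs enantiofacial selectivity, endo selectivity and cycloaddition in preference to a stepwise Mukaiyama aldol path; the unbranched, non-chelating aldehyde and the tightly bound chloride complex favour the concerted path, and the C49 silyl ether is too remote to interfere. Trifluoroacetic acid then removes methanol and the silyl group from 14, and because enolisation of the vinylogous ester towards C42 is cross-conjugated and slow, the cis relationship should be kept.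

Step 8
Reactants: 15 (2R,3S)-2-[(6R)-6-(tert-butyldiphenylsilyloxy)heptyl]-3-methyl-2,3-dihydro-4H-pyran-4-one
Product: 16 (2R,3S,6S)-2-[(6R)-6-(tert-butyldiphenylsilyloxy)heptyl]-6-methoxy-3-methyltetrahydro-4H-pyran-4-one
Conditions: MeOH, camphor-10-sulfonic acid (10 mol%), 0 °C to rt; Et3N quench
Reagents that add atoms: methanol CO
Why: Acid-catalysed conjugate addition of methanol to the vinylogous ester proceeds through the ring oxocarbenium ion; the anomeric effect should place the new methoxy group axial (trans to the C43 chain), and C39 keeps the aldehyde oxidation level.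

Step 9
Reactants: 16 (2R,3S,6S)-2-[(6R)-6-(tert-butyldiphenylsilyloxy)heptyl]-6-methoxy-3-methyltetrahydro-4H-pyran-4-one
Product: 17 (2R,3R,4S,6S)-2-[(6R)-6-(tert-butyldiphenylsilyloxy)heptyl]-6-methoxy-3-methyltetrahydro-2H-pyran-4-ol
Conditions: K[(s-Bu)3BH], THF, −78 °C; aq. NH4Cl
Reagents that add atoms: none
Why: K-Selectride reduction; the bulky hydride enters equatorially, away from the axial methoxy group that blocks the axial path, so the C41 hydroxyl becomes axial and trans to the C42 methyl, which is the syn,syn triad of the open chain.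

Step 10
Reactants: 17 (2R,3R,4S,6S)-2-[(6R)-6-(tert-butyldiphenylsilyloxy)heptyl]-6-methoxy-3-methyltetrahydro-2H-pyran-4-ol
Product: 18 (2R,3R,4S,6S)-2-[(6R)-6-(tert-butyldiphenylsilyloxy)heptyl]-6-methoxy-4-(4-methoxybenzyloxy)-3-methyltetrahydro-2H-pyran
Conditions: NaH, 4-MeOC6H4CH2Cl, Bu4NI (cat.), THF/DMF, 0 °C to rt
Reagents that add atoms: 4-methoxybenzyl chloride COc1ccc(CCl)cc1
Why: Williamson etherification; a benzyl-type ether cannot migrate to O43 and is the only group later removed by oxidation, which marks O41 for lactonisation.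

Step 11
Reactants: 18 (2R,3R,4S,6S)-2-[(6R)-6-(tert-butyldiphenylsilyloxy)heptyl]-6-methoxy-4-(4-methoxybenzyloxy)-3-methyltetrahydro-2H-pyran
Product: 19 (4S,5R,6R)-6-[(6R)-6-(tert-butyldiphenylsilyloxy)heptyl]-4-(4-methoxybenzyloxy)-5-methyltetrahydro-2H-pyran-2-ol (both anomers)
Conditions: AcOH/H2O/THF (3:1:1), 45 °C
Reagents that add atoms: water O
Why: Acetal hydrolysis; a 2-deoxy glycoside ionises easily, so conditions that spare the PMB and TBDPS ethers should suffice.

Step 12
Reactants: 20 2-(tert-butyldimethylsilyl)-1,3-dithiane; 21 (S)-2-[2-(benzyloxy)ethyl]oxirane; 22 (S)-2-(chloromethyl)oxirane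
Product: 24 tert-butyl{[(2S)-4-(benzyloxy)-1-(2-{[(2S)-oxiran-2-yl]methyl}-1,3-dithian-2-yl)butan-2-yl]oxy}dimethylsilane, via lithiated dithiane silyl ether 23 (not isolated)
Conditions: t-BuLi, Et2O, −78 to −45 °C; 21, −78 to −25 °C; then 22, THF/HMPA, −78 to 0 °C
Reagents that add atoms: none
Why: Three-component dithiane linchpin coupling: epoxide opening, solvent-triggered 1,4-Brook rearrangement and a second alkylation. The carbinol carbons of 21 and 22 are not touched, since the anion opens 22 at the ring CH2 and the alkoxide then closes onto CH2Cl.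

Step 13
Reactants: 25 (6-bromohexyloxy)(tert-butyl)dimethylsilane; 26 (R)-2-(chloromethyl)oxirane
Product: 29 (R)-tert-butyldimethyl{[7-(oxiran-2-yl)heptyl]oxy}silane, via Grignard reagent 27 (not isolated), via chlorohydrin 28 (not isolated)
Conditions: Mg, THF; CuI (10 mol%), 26, −40 to −20 °C; aq. NH4Cl; then NaOH, MeOH, 0 °C to rt on the crude chlorohydrin
Reagents that add atoms: none
Why: Copper-catalysed Grignard opening at the epoxide CH2 followed by base-induced closure onto the chloromethyl carbon; the C31 centre comes from 26 without any bond to it being broken.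

Step 14
Reactants: 20 2-(tert-butyldimethylsilyl)-1,3-dithiane; 29 (R)-tert-butyldimethyl{[7-(oxiran-2-yl)heptyl]oxy}silane; 24 epoxide from step 12
Product: 31 C21–C38 bis-dithiane alcohol (O21 benzyl; O23, O31 and O38 TBS; C27 hydroxyl free; dithianes at C25 and C29), via lithiated dithiane silyl ether 30 (not isolated)
Conditions: 20, t-BuLi, Et2O, −78 to −45 °C; 29, −78 to −25 °C; then 24, THF/HMPA, −78 to −20 °C
Reagents that add atoms: none
Why: Second linchpin coupling of the same type; opening 29 gives the C31 alkoxide, Brook rearrangement silylates it and the new dithiane anion opens 24 at C28, which leaves the C27 hydroxyl free.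

Step 15
Reactants: 31 C21–C38 bis-dithiane alcohol
Product: 32 C21–C38 bis-dithiane with O23, O27, O31 and O38 as TBS ethers
Conditions: t-BuMe2SiOSO2CF3, 2,6-lutidine, CH2Cl2, −78 to 0 °C
Reagents that add atoms: tert-butyldimethylsilyl trifluoromethanesulfonate CC(C)(C)[Si](C)(C)OS(=O)(=O)C(F)(F)F
Why: Silyl triflate silylation of the remaining secondary hydroxyl.

Step 16
Reactants: 32 C21–C38 bis-dithiane tetrakis-TBS ether
Product: 33 (3R,7R,11R)-3,7,11,18-tetrakis(tert-butyldimethylsilyloxy)octadecan-1-ol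
Conditions: Raney Ni (W-2), H2 (1 atm), EtOH, 60 °C
Reagents that add atoms: none
Why: Raney nickel desulfurisation turns both dithiane carbons into the methylenes C25 and C29, and the same reagent hydrogenolyses the benzyl ether; no alkene is present yet and silyl ethers are inert.

Step 17
Reactants: 33 (3R,7R,11R)-3,7,11,18-tetrakis(tert-butyldimethylsilyloxy)octadecan-1-ol
Product: 34 (3R,7R,11R)-3,7,11,18-tetrakis(tert-butyldimethylsilyloxy)octadecyl 2,2-dimethylpropanoate
Conditions: t-BuCOCl, pyridine, 4-(dimethylamino)pyridine (cat.), CH2Cl2, 0 °C to rt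
Reagents that add atoms: pivaloyl chloride CC(C)(C)C(=O)Cl
Why: Acylation of the primary alcohol; the pivalate withstands fluoride, ylide and silylation conditions and is later removed by hydride alone.

Step 18
Reactants: 34 pivalate from step 17
Product: 35 (3R,7R,11R)-3,7,11-tris(tert-butyldimethylsilyloxy)-18-hydroxyoctadecyl 2,2-dimethylpropanoate
Conditions: HF·pyridine, pyridine, THF, 0 °C to rt
Reagents that add atoms: none
Why: Buffered fluoride cleaves the unhindered primary silyl ether much faster than the three secondary ones.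

Step 19
Reactants: 35 hydroxy pivalate from step 18
Product: 36 (3R,7R,11R)-3,7,11-tris(tert-butyldimethylsilyloxy)-18-iodooctadecyl 2,2-dimethylpropanoate
Conditions: I2, PPh3, imidazole, CH2Cl2, 0 °C to rt
Reagents that add atoms: iodine II
Why: Appel-type iodination of a primary alcohol through the alkoxyphosphonium ion.

Step 20
Reactants: 36 iodide from step 19
Product: 37 [(8R,12R,16R)-8,12,16-tris(tert-butyldimethylsilyloxy)-18-(pivaloyloxy)octadecyl]triphenylphosphonium iodide
Conditions: PPh3, i-Pr2NEt (cat.), MeCN, 80 °C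
Reagents that add atoms: triphenylphosphine c1ccc(cc1)P(c1ccccc1)c1ccccc1
Why: SN2 quaternisation of the primary iodide; the amine buffer protects the silyl ethers from traces of acid.

Step 21
Reactants: 38 methyl (S)-3-hydroxy-2-methylpropanoate
Product: 39 methyl (S)-3-(tert-butyldimethylsilyloxy)-2-methylpropanoate
Conditions: t-BuMe2SiCl, imidazole, CH2Cl2, rt
Reagents that add atoms: tert-butyl(chloro)dimethylsilane CC(C)(C)[Si](C)(C)Cl
Why: Standard silylation; the C18 stereocentre is bought.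

Step 22
Reactants: 39 methyl (S)-3-(tert-butyldimethylsilyloxy)-2-methylpropanoate
Product: 40 (S)-3-(tert-butyldimethylsilyloxy)-2-methylpropanal
Conditions: i-Bu2AlH, CH2Cl2, −78 °C; MeOH, then aq. sodium potassium tartrate
Reagents that add atoms: none
Why: Partial reduction of the ester; the tetrahedral aluminium hemiacetal is stable at −78 °C and releases the aldehyde on work-up without loss of the α-centre.

Step 23
Reactants: 40 (S)-3-(tert-butyldimethylsilyloxy)-2-methylpropanal
Product: 41 (S)-tert-butyl[2-(1,3-dithian-2-yl)propoxy]dimethylsilane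
Conditions: HS(CH2)3SH, MgBr2·OEt2, Et2O, rt
Reagents that add atoms: propane-1,3-dithiol SCCCS
Why: Lewis-acid-mediated thioacetalisation; the mild magnesium salt should spare the silyl ether and the α-stereocentre.

Step 24
Reactants: 41 (S)-tert-butyl[2-(1,3-dithian-2-yl)propoxy]dimethylsilane; 26 (R)-2-(chloromethyl)oxirane
Product: 43 tert-butyldimethyl{[(2S)-2-(2-{[(2R)-oxiran-2-yl]methyl}-1,3-dithian-2-yl)propyl]oxy}silane, via 2-lithio dithiane 42 (not isolated)
Conditions: t-BuLi, THF/HMPA (10:1), −78 °C; 26, −78 to 0 °C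
Reagents that add atoms: none
Why: Alkylation of a lithiated 2-alkyl-1,3-dithiane; the anion opens 26 at the ring CH2 and the alkoxide closes onto CH2Cl, so the C15 centre comes from 26 with its C–O bond intact.

Step 25
Reactants: 44 1,3-dithiane; 24 epoxide from step 12
Product: 46 C5–C13 alcohol (O5 benzyl, O7 TBS, C9 dithiane, C11 hydroxyl, C13 as 1,3-dithian-2-yl), via 2-lithio-1,3-dithiane 45 (not isolated)
Conditions: n-BuLi, THF, −30 °C; 24, −30 to 0 °C
Reagents that add atoms: none
Why: Epoxide opening by the dithiane anion at the terminal carbon C12; the C11 carbinol is not involved.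

Step 26
Reactants: 46 C5–C13 alcohol; 43 epoxide from step 24
Product: 48 C5–C19 tris-dithiane diol (dithianes at C9, C13 and C17; hydroxyls at C11 and C15; O7 and O19 TBS; O5 benzyl), via dilithio species 47 (not isolated)
Conditions: t-BuLi (2.2 equiv), THF/HMPA (10:1), −78 °C; 43, −78 to −20 °C
Reagents that add atoms: none
Why: Second alkylation of the same dithiane carbon; the first equivalent of base forms the C11 alkoxide and the second removes the only remaining dithiane proton (C13), which opens 43 at C14 and leaves both C11 and C15 hydroxyls free for the reduction.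

Step 27
Reactants: 48 C5–C19 tris-dithiane diol
Product: 49 C5–C19 triketone diol (ketones at C9, C13 and C17)
Conditions: Hg(ClO4)2·3H2O (divalent mercury), CaCO3, THF/H2O (5:1), 0 °C
Reagents that add atoms: water O
Why: Thiophilic-metal-assisted dithiane hydrolysis under carbonate buffer, which should spare the silyl ethers, the β-hydroxy ketones and the C18 centre next to the C17 ketone.

Step 28
Reactants: 49 C5–C19 triketone diol
Product: 50 C5–C19 pentaol (hydroxyls at C9, C11, C13, C15 and C17, all 1,3-anti)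
Conditions: Me4NBH(OAc)3, MeCN/AcOH (1:1), −30 to −20 °C
Reagents that add atoms: none
Why: Evans–Saksena reduction; each free hydroxyl exchanges onto boron and delivers hydride through a chair transition state to give the 1,3-anti diol. O11 directs C9 and C13, O15 directs C13 and C17, and the two demands on C13 coincide because O11 and O15 are syn to each other.

Step 29
Reactants: 50 C5–C19 pentaol
Product: 51 C5–C19 heptakis-TBS ether (O7, O9, O11, O13, O15, O17 and O19 silylated; O5 benzyl)
Conditions: t-BuMe2SiOSO2CF3 (excess), 2,6-lutidine, CH2Cl2, 0 °C to rt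
Reagents that add atoms: tert-butyldimethylsilyl trifluoromethanesulfonate CC(C)(C)[Si](C)(C)OS(=O)(=O)C(F)(F)F
Why: Exhaustive silylation with the silyl triflate, which is reactive enough for the crowded polyol.

Step 30
Reactants: 51 C5–C19 heptakis-TBS ether
Product: 52 C5 primary alcohol of the C5–C19 fragment
Conditions: H2 (1 atm), Pd(OH)2 on carbon, EtOAc, rt
Reagents that add atoms: none
Why: Hydrogenolysis of the benzyl ether; the fragment contains no alkene and silyl ethers are inert.

Step 31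
Reactants: 52 C5 primary alcohol
Product: 53 C5 aldehyde of the C5–C19 fragment
Conditions: Dess–Martin periodinane, NaHCO3, CH2Cl2, 0 °C to rt
Reagents that add atoms: none
Why: Buffered periodinane oxidation gives the β-silyloxy aldehyde without elimination.

Step 32
Reactants: 53 C5 aldehyde; 54 methyl 2-[bis(2,2,2-trifluoroethoxy)phosphoryl]propanoate
Product: 56 methyl (Z)-2-methylalk-2-enoate of the C3–C19 fragment (C3 as methyl ester, methyl on C4, (4Z) alkene, O19 primary TBS ether), via potassium phosphonopropanoate carbanion 55 (not isolated)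
Conditions: 54, KN(SiMe3)2, 18-crown-6, THF, −78 °C; then 53, −78 °C; aq. NH4Cl
Reagents that add atoms: none
Why: Still–Gennari olefination; with the electron-poor bis(trifluoroethyl) phosphonate and a dissociated potassium counter-ion the oxaphosphetane collapses faster than it equilibrates, so the kinetic Z enoate should form, with the ester carbon C3 cis to C6. The carbanion is preformed and weakly basic, so the β-silyloxy aldehyde should not eliminate.

Step 33
Reactants: 56 methyl (Z)-2-methylalk-2-enoate of the C3–C19 fragment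
Product: 57 (Z)-allylic alcohol of the C3–C19 fragment (C3 primary alcohol)
Conditions: i-Bu2AlH (2.5 equiv), CH2Cl2, −78 °C; aq. sodium potassium tartrate
Reagents that add atoms: none
Why: 1,2-Reduction of the conjugated ester by the aluminium hydride gives the allylic alcohol; the silyl ethers are inert and the alkene geometry is not touched.

Step 34
Reactants: 57 (Z)-allylic alcohol of the C3–C19 fragment
Product: 58 (Z)-enal of the C3–C19 fragment (C3 aldehyde, methyl on C4)
Conditions: Dess–Martin periodinane, NaHCO3, CH2Cl2, 0 °C; used directly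
Reagents that add atoms: none
Why: Buffered periodinane oxidation of the primary allylic alcohol; neutral conditions and immediate use should keep the (4Z) geometry of the α-methyl enal.

Step 35
Reactants: 58 (Z)-enal of the C3–C19 fragment; 59 methyl 2-[bis(2,2,2-trifluoroethoxy)phosphoryl]acetate
Product: 61 methyl (2Z,4Z)-dienoate of the C1–C19 fragment (O19 primary TBS ether), via potassium phosphonoacetate carbanion 60 (not isolated)
Conditions: 59, KN(SiMe3)2, 18-crown-6, THF, −78 °C; then 58, −78 °C; aq. NH4Cl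
Reagents that add atoms: none
Why: Second Still–Gennari olefination; kinetic control again gives the Z alkene, now C2=C3 with C1 cis to C4, and the low temperature and the absence of free base should leave the (4Z) alkene as it is.

Step 36
Reactants: 61 methyl (2Z,4Z)-dienoate
Product: 62 C19 primary alcohol of the C1–C19 fragment
Conditions: HF·pyridine, pyridine, THF, 0 °C to rt
Reagents that add atoms: none
Why: Buffered fluoride removes the single primary silyl ether in preference to the six secondary ones; the dienoate is inert.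

Step 37
Reactants: 62 C19 primary alcohol
Product: 63 C19 aldehyde of the C1–C19 fragment
Conditions: Dess–Martin periodinane, NaHCO3, CH2Cl2, 0 °C; used directly
Reagents that add atoms: none
Why: Neutral periodinane oxidation gives the α-methyl aldehyde without epimerisation at C18 if it is used at once.

Step 38
Reactants: 37 phosphonium iodide from step 20; 19 lactol from step 11
Product: 65 C21–C50 (38Z)-alkene with free C43 hydroxyl (O21 pivalate, O41 PMB, O49 TBDPS), via phosphorus ylide 64 (not isolated)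
Conditions: 37 (2.2 equiv), NaN(SiMe3)2 (2.1 equiv), THF, −78 to 0 °C; 19, −78 °C to rt
Reagents that add atoms: none
Why: Wittig reaction of a non-stabilised ylide with the open hydroxy-aldehyde form of the lactol gives the Z alkene by kinetic oxaphosphetane formation; ring opening frees O43, the second equivalent of ylide serving as base for the lactol hydroxyl.

Step 39
Reactants: 65 C21–C50 alkene with free C43 hydroxyl
Product: 66 C43 TBS ether of the C21–C50 alkene
Conditions: t-BuMe2SiOSO2CF3, 2,6-lutidine, CH2Cl2, −78 to 0 °C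
Reagents that add atoms: tert-butyldimethylsilyl trifluoromethanesulfonate CC(C)(C)[Si](C)(C)OS(=O)(=O)C(F)(F)F
Why: Silyl triflate silylation of the hindered secondary hydroxyl; O41 and O43 are now permanently differentiated.

Step 40
Reactants: 66 C43 TBS ether
Product: 67 C21 primary alcohol of the C21–C50 fragment
Conditions: i-Bu2AlH, CH2Cl2, −78 °C; aq. sodium potassium tartrate
Reagents that add atoms: none
Why: Reductive cleavage of the only ester; ethers, silyl ethers and the alkene are inert to the hydride.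

Step 41
Reactants: 67 C21 primary alcohol
Product: 68 C21 aldehyde of the C21–C50 fragment
Conditions: Dess–Martin periodinane, NaHCO3, CH2Cl2, 0 °C to rt
Reagents that add atoms: none
Why: Buffered periodinane oxidation of the primary alcohol.

Step 42
Reactants: 68 C21 aldehyde; 69 ethyltriphenylphosphonium iodide
Product: 72 C20–C50 (20Z)-alkenyl iodide (iodine and methyl on C20), via iodoethylphosphonium iodide 70 (not isolated), via iodo ylide 71 (not isolated)
Conditions: 69, n-BuLi, THF, 0 °C; I2, −78 °C; NaN(SiMe3)2, −78 to −20 °C; 68, −78 °C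
Reagents that add atoms: iodine II
Why: Stork–Zhao-type Wittig olefination with the α-iodo ylide gives the (Z)-2-iodoalkene under kinetic control, with iodine cis to C22, which becomes the C19/C22-cis relationship of the target; no stereocentre is affected.

Step 43
Reactants: 72 C20–C50 (20Z)-alkenyl iodide; 63 C19 aldehyde of the C1–C19 fragment
Product: 75 C1–C50 allylic alcohol (free C19 hydroxyl, methyl ester, O41 PMB), via alkenyllithium 73 (not isolated), via alkenylmagnesium bromide 74 (not isolated)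
Conditions: 72, t-BuLi (2.05 equiv), Et2O, −78 °C; MgBr2·OEt2, −78 °C; 63, −78 to −40 °C; aq. NH4Cl
Reagents that add atoms: none
Why: Iodine–lithium exchange and transmetalation occur with retention of alkene geometry, and the alkenylmagnesium adds to the aldehyde in preference to the ester. C19 is set by Felkin–Anh addition, reinforced by 1,3-anti induction from the anti-placed C17 silyloxy group, which gives 18,19-syn and 17,19-anti.

Step 44
Reactants: 75 C1–C50 allylic alcohol
Product: 76 C19 TBS ether of the C1–C50 chain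
Conditions: t-BuMe2SiOSO2CF3, 2,6-lutidine, CH2Cl2, −78 to 0 °C
Reagents that add atoms: tert-butyldimethylsilyl trifluoromethanesulfonate CC(C)(C)[Si](C)(C)OS(=O)(=O)C(F)(F)F
Why: Silylation of the hindered allylic hydroxyl under non-acidic conditions avoids allylic ionisation.

Step 45
Reactants: 76 C19 TBS ether of the C1–C50 chain
Product: 77 C41 alcohol of the C1–C50 methyl ester
Conditions: 2,3-dichloro-5,6-dicyano-1,4-benzoquinone, CH2Cl2/pH 7 buffer, 0 °C
Reagents that add atoms: none
Why: Oxidative cleavage of the single PMB ether by hydride abstraction from the electron-rich benzylic position; the electron-poor dienoate and the isolated alkenes should not react.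

Step 46
Reactants: 77 C41 alcohol of the C1–C50 methyl ester
Product: 78 seco acid (C1 carboxylic acid, free C41 hydroxyl)
Conditions: LiOH·H2O, THF/MeOH/H2O (4:1:1), rt; acidification to pH 4 with dilute HCl at 0 °C
Reagents that add atoms: lithium hydroxide [Li+].[OH-]
Why: Saponification of the unhindered methyl ester by acyl–oxygen cleavage; room temperature should avoid deconjugation of the diene.

Step 47
Reactants: 78 seco acid
Product: 80 fully silylated 42-membered macrolactone, via mixed anhydride 79 (not isolated)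
Conditions: 2,4,6-Cl3C6H2COCl, Et3N, THF, rt; then slow addition to 4-(dimethylamino)pyridine in toluene (about 0.5 mM), rt
Reagents that add atoms: none
Why: Yamaguchi macrolactonisation; the mixed anhydride is attacked regioselectively at the dienoyl carbonyl and the only free hydroxyl, O41, closes the strain-free 42-membered ring at high dilution with retention at C41.

Step 48
Reactants: 80 fully silylated 42-membered macrolactone
Product: 81 target macrolide
Conditions: HF·pyridine, pyridine, THF, 0 °C to rt (extended)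
Reagents that add atoms: none
Why: Global desilylation by buffered fluoride removes eleven TBS ethers and the TBDPS ether without base, so the dienoate geometry and the position of the ester should be kept.

## Compound list

1 | 5-bromopent-1-ene | C=CCCCBr | starting material
2 | (R)-2-methyloxirane | C[C@@H]1CO1 | starting material
3 | pent-4-enylmagnesium bromide | C=CCCC[Mg]Br | intermediate (not isolated)
4 | (R)-oct-7-en-2-ol | C=CCCCC[C@@H](C)O | intermediate
5 | (R)-tert-butyl(oct-7-en-2-yloxy)diphenylsilane | C=CCCCC[C@@H](C)O[Si](c1ccccc1)(c1ccccc1)C(C)(C)C | intermediate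
6 | B-[(7R)-7-(tert-butyldiphenylsilyloxy)octyl]-9-borabicyclo[3.3.1]nonane | C1CCC2CCCC1B2CCCCCC[C@@H](C)O[Si](c3ccccc3)(c4ccccc4)C(C)(C)C | intermediate (not isolated)
7 | (R)-7-(tert-butyldiphenylsilyloxy)octan-1-ol | OCCCCCC[C@@H](C)O[Si](c1ccccc1)(c1ccccc1)C(C)(C)C | intermediate
8 | (R)-7-(tert-butyldiphenylsilyloxy)octanal (C43–C50) | O=CCCCCC[C@@H](C)O[Si](c1ccccc1)(c1ccccc1)C(C)(C)C | intermediate
9 | propanoyl chloride | CCC(=O)Cl | starting material
10 | methoxyethene | COC=C | starting material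
11 | 1-chloro-1-methoxypentan-3-one | CCC(=O)CC(Cl)OC | intermediate (not isolated)
12 | (E)-1-methoxypent-1-en-3-one | CCC(=O)/C=C/OC | intermediate
13 | (1E,3Z)-1-methoxy-3-(trimethylsilyloxy)penta-1,3-diene | CO/C=C/C(O[Si](C)(C)C)=C/C | intermediate
14 | all-cis 2-methoxy-5-methyl-6-[(6R)-6-(tert-butyldiphenylsilyloxy)heptyl]-4-(trimethylsilyloxy)-5,6-dihydro-2H-pyran | C[Si](C)(C)OC1=C[C@H](OC)O[C@H](CCCCC[C@@H](C)O[Si](c2ccccc2)(c3ccccc3)C(C)(C)C)[C@@H]1C | intermediate (not isolated)
15 | (2R,3S)-2-[(6R)-6-(tert-butyldiphenylsilyloxy)heptyl]-3-methyl-2,3-dihydro-4H-pyran-4-one (C39–C50) | O=C1C=CO[C@H](CCCCC[C@@H](C)O[Si](c2ccccc2)(c3ccccc3)C(C)(C)C)[C@@H]1C | intermediate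
16 | (2R,3S,6S)-2-[(6R)-6-(tert-butyldiphenylsilyloxy)heptyl]-6-methoxy-3-methyltetrahydro-4H-pyran-4-one | O=C1C[C@@H](OC)O[C@H](CCCCC[C@@H](C)O[Si](c2ccccc2)(c3ccccc3)C(C)(C)C)[C@@H]1C | intermediate
17 | (2R,3R,4S,6S)-2-[(6R)-6-(tert-butyldiphenylsilyloxy)heptyl]-6-methoxy-3-methyltetrahydro-2H-pyran-4-ol | O[C@H]1C[C@@H](OC)O[C@H](CCCCC[C@@H](C)O[Si](c2ccccc2)(c3ccccc3)C(C)(C)C)[C@@H]1C | intermediate
18 | (2R,3R,4S,6S)-2-[(6R)-6-(tert-butyldiphenylsilyloxy)heptyl]-6-methoxy-4-(4-methoxybenzyloxy)-3-methyltetrahydro-2H-pyran | COc1ccc(CO[C@H]2C[C@@H](OC)O[C@H](CCCCC[C@@H](C)O[Si](c3ccccc3)(c4ccccc4)C(C)(C)C)[C@@H]2C)cc1 | intermediate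
19 | (4S,5R,6R)-6-[(6R)-6-(tert-butyldiphenylsilyloxy)heptyl]-4-(4-methoxybenzyloxy)-5-methyltetrahydro-2H-pyran-2-ol, both anomers | COc1ccc(CO[C@H]2CC(O)O[C@H](CCCCC[C@@H](C)O[Si](c3ccccc3)(c4ccccc4)C(C)(C)C)[C@@H]2C)cc1 | intermediate
20 | 2-(tert-butyldimethylsilyl)-1,3-dithiane | C[Si](C)(C(C)(C)C)C1SCCCS1 | starting material
21 | (S)-2-[2-(benzyloxy)ethyl]oxirane | C(OCC[C@H]1CO1)c1ccccc1 | starting material
22 | (S)-2-(chloromethyl)oxirane | C1[C@H](O1)CCl | starting material
23 | 2-lithio-2-[(2S)-4-(benzyloxy)-2-(tert-butyldimethylsilyloxy)butyl]-1,3-dithiane | C(OCC[C@H](O[Si](C)(C)C(C)(C)C)CC1([Li])SCCCS1)c1ccccc1 | intermediate (not isolated)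
24 | tert-butyl{[(2S)-4-(benzyloxy)-1-(2-{[(2S)-oxiran-2-yl]methyl}-1,3-dithian-2-yl)butan-2-yl]oxy}dimethylsilane (C21–C28 and C5–C12) | C(OCC[C@H](O[Si](C)(C)C(C)(C)C)CC1(SCCCS1)C[C@H]1CO1)c1ccccc1 | intermediate
25 | (6-bromohexyloxy)(tert-butyl)dimethylsilane | BrCCCCCCO[Si](C)(C)C(C)(C)C | starting material
26 | (R)-2-(chloromethyl)oxirane | ClC[C@H]1CO1 | starting material
27 | [6-(tert-butyldimethylsilyloxy)hexyl]magnesium bromide | Br[Mg]CCCCCCO[Si](C)(C)C(C)(C)C | intermediate (not isolated)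
28 | (R)-9-(tert-butyldimethylsilyloxy)-1-chlorononan-2-ol | ClC[C@H](O)CCCCCCCO[Si](C)(C)C(C)(C)C | intermediate (not isolated)
29 | (R)-tert-butyldimethyl{[7-(oxiran-2-yl)heptyl]oxy}silane (C30–C38) | C1[C@H](O1)CCCCCCCO[Si](C)(C)C(C)(C)C | intermediate
30 | 2-lithio-2-[(2R)-2,9-bis(tert-butyldimethylsilyloxy)nonyl]-1,3-dithiane | [Li]C1(C[C@H](O[Si](C)(C)C(C)(C)C)CCCCCCCO[Si](C)(C)C(C)(C)C)SCCCS1 | intermediate (not isolated)
31 | C21–C38 bis-dithiane alcohol (O21 Bn; O23, O31, O38 TBS; C27 OH; dithianes at C25, C29) | C(OCC[C@H](O[Si](C)(C)C(C)(C)C)CC1(SCCCS1)C[C@H](O)CC1(SCCCS1)C[C@H](O[Si](C)(C)C(C)(C)C)CCCCCCCO[Si](C)(C)C(C)(C)C)c1ccccc1 | intermediate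
32 | C21–C38 bis-dithiane tetrakis-TBS ether | C(OCC[C@H](O[Si](C)(C)C(C)(C)C)CC1(SCCCS1)C[C@H](O[Si](C)(C)C(C)(C)C)CC1(SCCCS1)C[C@H](O[Si](C)(C)C(C)(C)C)CCCCCCCO[Si](C)(C)C(C)(C)C)c1ccccc1 | intermediate
33 | (3R,7R,11R)-3,7,11,18-tetrakis(tert-butyldimethylsilyloxy)octadecan-1-ol | OCC[C@H](O[Si](C)(C)C(C)(C)C)CCC[C@H](O[Si](C)(C)C(C)(C)C)CCC[C@H](O[Si](C)(C)C(C)(C)C)CCCCCCCO[Si](C)(C)C(C)(C)C | intermediate
34 | (3R,7R,11R)-3,7,11,18-tetrakis(tert-butyldimethylsilyloxy)octadecyl 2,2-dimethylpropanoate | CC(C)(C)C(=O)OCC[C@H](O[Si](C)(C)C(C)(C)C)CCC[C@H](O[Si](C)(C)C(C)(C)C)CCC[C@H](O[Si](C)(C)C(C)(C)C)CCCCCCCO[Si](C)(C)C(C)(C)C | intermediate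
35 | (3R,7R,11R)-3,7,11-tris(tert-butyldimethylsilyloxy)-18-hydroxyoctadecyl 2,2-dimethylpropanoate | CC(C)(C)C(=O)OCC[C@H](O[Si](C)(C)C(C)(C)C)CCC[C@H](O[Si](C)(C)C(C)(C)C)CCC[C@H](O[Si](C)(C)C(C)(C)C)CCCCCCCO | intermediate
36 | (3R,7R,11R)-3,7,11-tris(tert-butyldimethylsilyloxy)-18-iodooctadecyl 2,2-dimethylpropanoate | CC(C)(C)C(=O)OCC[C@H](O[Si](C)(C)C(C)(C)C)CCC[C@H](O[Si](C)(C)C(C)(C)C)CCC[C@H](O[Si](C)(C)C(C)(C)C)CCCCCCCI | intermediate
37 | [(8R,12R,16R)-8,12,16-tris(tert-butyldimethylsilyloxy)-18-(pivaloyloxy)octadecyl]triphenylphosphonium iodide (C21–C38) | CC(C)(C)C(=O)OCC[C@H](O[Si](C)(C)C(C)(C)C)CCC[C@H](O[Si](C)(C)C(C)(C)C)CCC[C@H](O[Si](C)(C)C(C)(C)C)CCCCCCC[P+](c1ccccc1)(c1ccccc1)c1ccccc1.[I-] | intermediate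
38 | methyl (S)-3-hydroxy-2-methylpropanoate | COC(=O)[C@@H](C)CO | starting material
39 | methyl (S)-3-(tert-butyldimethylsilyloxy)-2-methylpropanoate | COC(=O)[C@@H](C)CO[Si](C)(C)C(C)(C)C | intermediate
40 | (S)-3-(tert-butyldimethylsilyloxy)-2-methylpropanal | O=C[C@@H](C)CO[Si](C)(C)C(C)(C)C | intermediate
41 | (S)-tert-butyl[2-(1,3-dithian-2-yl)propoxy]dimethylsilane | C1CSC(SC1)[C@@H](C)CO[Si](C)(C)C(C)(C)C | intermediate
42 | 2-lithio derivative of 41 | [Li]C1(SCCCS1)[C@@H](C)CO[Si](C)(C)C(C)(C)C | intermediate (not isolated)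
43 | tert-butyldimethyl{[(2S)-2-(2-{[(2R)-oxiran-2-yl]methyl}-1,3-dithian-2-yl)propyl]oxy}silane (C14–C19) | C1[C@H](O1)CC1(SCCCS1)[C@@H](C)CO[Si](C)(C)C(C)(C)C | intermediate
44 | 1,3-dithiane | C1CSCSC1 | starting material
45 | 2-lithio-1,3-dithiane | [Li]C1SCCCS1 | intermediate (not isolated)
46 | C5–C13 alcohol (O5 Bn, O7 TBS, C9 dithiane, C11 OH, C13 1,3-dithian-2-yl) | C(OCC[C@H](O[Si](C)(C)C(C)(C)C)CC1(SCCCS1)C[C@H](O)CC1SCCCS1)c1ccccc1 | intermediate
47 | O11,C13-dilithio derivative of 46 | C(OCC[C@H](O[Si](C)(C)C(C)(C)C)CC1(SCCCS1)C[C@H](O[Li])CC1([Li])SCCCS1)c1ccccc1 | intermediate (not isolated)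
48 | C5–C19 tris-dithiane diol | C(OCC[C@H](O[Si](C)(C)C(C)(C)C)CC1(SCCCS1)C[C@H](O)CC1(SCCCS1)C[C@H](O)CC1(SCCCS1)[C@@H](C)CO[Si](C)(C)C(C)(C)C)c1ccccc1 | intermediate
49 | C5–C19 triketone diol (C9, C13, C17 ketones) | C(OCC[C@H](O[Si](C)(C)C(C)(C)C)CC(=O)C[C@H](O)CC(=O)C[C@H](O)CC(=O)[C@@H](C)CO[Si](C)(C)C(C)(C)C)c1ccccc1 | intermediate
50 | C5–C19 pentaol (C9, C11, C13, C15, C17 OH) | C(OCC[C@H](O[Si](C)(C)C(C)(C)C)C[C@@H](O)C[C@H](O)C[C@@H](O)C[C@H](O)C[C@@H](O)[C@@H](C)CO[Si](C)(C)C(C)(C)C)c1ccccc1 | intermediate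
51 | C5–C19 heptakis-TBS ether, O5 benzyl | C(OCC[C@H](O[Si](C)(C)C(C)(C)C)C[C@@H](O[Si](C)(C)C(C)(C)C)C[C@H](O[Si](C)(C)C(C)(C)C)C[C@@H](O[Si](C)(C)C(C)(C)C)C[C@H](O[Si](C)(C)C(C)(C)C)C[C@@H](O[Si](C)(C)C(C)(C)C)[C@@H](C)CO[Si](C)(C)C(C)(C)C)c1ccccc1 | intermediate
52 | C5 alcohol of the C5–C19 heptakis-TBS ether | OCC[C@H](O[Si](C)(C)C(C)(C)C)C[C@@H](O[Si](C)(C)C(C)(C)C)C[C@H](O[Si](C)(C)C(C)(C)C)C[C@@H](O[Si](C)(C)C(C)(C)C)C[C@H](O[Si](C)(C)C(C)(C)C)C[C@@H](O[Si](C)(C)C(C)(C)C)[C@@H](C)CO[Si](C)(C)C(C)(C)C | intermediate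
53 | C5 aldehyde of the C5–C19 heptakis-TBS ether | O=CC[C@H](O[Si](C)(C)C(C)(C)C)C[C@@H](O[Si](C)(C)C(C)(C)C)C[C@H](O[Si](C)(C)C(C)(C)C)C[C@@H](O[Si](C)(C)C(C)(C)C)C[C@H](O[Si](C)(C)C(C)(C)C)C[C@@H](O[Si](C)(C)C(C)(C)C)[C@@H](C)CO[Si](C)(C)C(C)(C)C | intermediate
54 | methyl 2-[bis(2,2,2-trifluoroethoxy)phosphoryl]propanoate | COC(=O)C(C)P(=O)(OCC(F)(F)F)OCC(F)(F)F | starting material
55 | potassium carbanion of 54 | COC(=O)[C-](C)P(=O)(OCC(F)(F)F)OCC(F)(F)F.[K+] | intermediate (not isolated)
56 | methyl (Z)-2-methylalk-2-enoate of the C3–C19 fragment (C3 ester, methyl on C4, (4Z) alkene, O19 TBS) | COC(=O)/C(C)=C\C[C@H](O[Si](C)(C)C(C)(C)C)C[C@@H](O[Si](C)(C)C(C)(C)C)C[C@H](O[Si](C)(C)C(C)(C)C)C[C@@H](O[Si](C)(C)C(C)(C)C)C[C@H](O[Si](C)(C)C(C)(C)C)C[C@@H](O[Si](C)(C)C(C)(C)C)[C@@H](C)CO[Si](C)(C)C(C)(C)C | intermediate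
57 | (Z)-allylic alcohol of the C3–C19 fragment (C3 primary alcohol) | OC/C(C)=C\C[C@H](O[Si](C)(C)C(C)(C)C)C[C@@H](O[Si](C)(C)C(C)(C)C)C[C@H](O[Si](C)(C)C(C)(C)C)C[C@@H](O[Si](C)(C)C(C)(C)C)C[C@H](O[Si](C)(C)C(C)(C)C)C[C@@H](O[Si](C)(C)C(C)(C)C)[C@@H](C)CO[Si](C)(C)C(C)(C)C | intermediate
58 | (Z)-enal of the C3–C19 fragment (C3 aldehyde, methyl on C4) | O=C/C(C)=C\C[C@H](O[Si](C)(C)C(C)(C)C)C[C@@H](O[Si](C)(C)C(C)(C)C)C[C@H](O[Si](C)(C)C(C)(C)C)C[C@@H](O[Si](C)(C)C(C)(C)C)C[C@H](O[Si](C)(C)C(C)(C)C)C[C@@H](O[Si](C)(C)C(C)(C)C)[C@@H](C)CO[Si](C)(C)C(C)(C)C | intermediate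
59 | methyl 2-[bis(2,2,2-trifluoroethoxy)phosphoryl]acetate | COC(=O)CP(=O)(OCC(F)(F)F)OCC(F)(F)F | starting material
60 | potassium carbanion of 59 | COC(=O)[CH-]P(=O)(OCC(F)(F)F)OCC(F)(F)F.[K+] | intermediate (not isolated)
61 | methyl (2Z,4Z)-dienoate of the C1–C19 fragment, O19 TBS | COC(=O)/C=C\C(C)=C/C[C@H](O[Si](C)(C)C(C)(C)C)C[C@@H](O[Si](C)(C)C(C)(C)C)C[C@H](O[Si](C)(C)C(C)(C)C)C[C@@H](O[Si](C)(C)C(C)(C)C)C[C@H](O[Si](C)(C)C(C)(C)C)C[C@@H](O[Si](C)(C)C(C)(C)C)[C@@H](C)CO[Si](C)(C)C(C)(C)C | intermediate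
62 | C19 alcohol of the C1–C19 dienoate | COC(=O)/C=C\C(C)=C/C[C@H](O[Si](C)(C)C(C)(C)C)C[C@@H](O[Si](C)(C)C(C)(C)C)C[C@H](O[Si](C)(C)C(C)(C)C)C[C@@H](O[Si](C)(C)C(C)(C)C)C[C@H](O[Si](C)(C)C(C)(C)C)C[C@@H](O[Si](C)(C)C(C)(C)C)[C@@H](C)CO | intermediate
63 | C19 aldehyde of the C1–C19 dienoate | COC(=O)/C=C\C(C)=C/C[C@H](O[Si](C)(C)C(C)(C)C)C[C@@H](O[Si](C)(C)C(C)(C)C)C[C@H](O[Si](C)(C)C(C)(C)C)C[C@@H](O[Si](C)(C)C(C)(C)C)C[C@H](O[Si](C)(C)C(C)(C)C)C[C@@H](O[Si](C)(C)C(C)(C)C)[C@@H](C)C=O | intermediate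
64 | ylide of 37 | CC(C)(C)C(=O)OCC[C@H](O[Si](C)(C)C(C)(C)C)CCC[C@H](O[Si](C)(C)C(C)(C)C)CCC[C@H](O[Si](C)(C)C(C)(C)C)CCCCCCC=P(c1ccccc1)(c1ccccc1)c1ccccc1 | intermediate (not isolated)
65 | C21–C50 (38Z)-alkene, free C43 OH, O21 Piv, O41 PMB, O49 TBDPS | CC(C)(C)C(=O)OCC[C@H](O[Si](C)(C)C(C)(C)C)CCC[C@H](O[Si](C)(C)C(C)(C)C)CCC[C@H](O[Si](C)(C)C(C)(C)C)CCCCCC/C=C\C[C@@H]([C@@H](C)[C@H](O)CCCCC[C@@H](C)O[Si](c2ccccc2)(c3ccccc3)C(C)(C)C)OCc1ccc(OC)cc1 | intermediate
66 | C43 TBS ether of 65 | CC(C)(C)C(=O)OCC[C@H](O[Si](C)(C)C(C)(C)C)CCC[C@H](O[Si](C)(C)C(C)(C)C)CCC[C@H](O[Si](C)(C)C(C)(C)C)CCCCCC/C=C\C[C@@H]([C@@H](C)[C@H](O[Si](C)(C)C(C)(C)C)CCCCC[C@@H](C)O[Si](c2ccccc2)(c3ccccc3)C(C)(C)C)OCc1ccc(OC)cc1 | intermediate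
67 | C21 alcohol of the C21–C50 fragment | OCC[C@H](O[Si](C)(C)C(C)(C)C)CCC[C@H](O[Si](C)(C)C(C)(C)C)CCC[C@H](O[Si](C)(C)C(C)(C)C)CCCCCC/C=C\C[C@@H]([C@@H](C)[C@H](O[Si](C)(C)C(C)(C)C)CCCCC[C@@H](C)O[Si](c2ccccc2)(c3ccccc3)C(C)(C)C)OCc1ccc(OC)cc1 | intermediate
68 | C21 aldehyde of the C21–C50 fragment | O=CC[C@H](O[Si](C)(C)C(C)(C)C)CCC[C@H](O[Si](C)(C)C(C)(C)C)CCC[C@H](O[Si](C)(C)C(C)(C)C)CCCCCC/C=C\C[C@@H]([C@@H](C)[C@H](O[Si](C)(C)C(C)(C)C)CCCCC[C@@H](C)O[Si](c2ccccc2)(c3ccccc3)C(C)(C)C)OCc1ccc(OC)cc1 | intermediate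
69 | ethyltriphenylphosphonium iodide | CC[P+](c1ccccc1)(c1ccccc1)c1ccccc1.[I-] | starting material
70 | (1-iodoethyl)triphenylphosphonium iodide | CC(I)[P+](c1ccccc1)(c1ccccc1)c1ccccc1.[I-] | intermediate (not isolated)
71 | (1-iodoethylidene)triphenylphosphorane | CC(I)=P(c1ccccc1)(c1ccccc1)c1ccccc1 | intermediate (not isolated)
72 | C20–C50 (20Z)-alkenyl iodide | I/C(C)=C\C[C@H](O[Si](C)(C)C(C)(C)C)CCC[C@H](O[Si](C)(C)C(C)(C)C)CCC[C@H](O[Si](C)(C)C(C)(C)C)CCCCCC/C=C\C[C@@H]([C@@H](C)[C@H](O[Si](C)(C)C(C)(C)C)CCCCC[C@@H](C)O[Si](c2ccccc2)(c3ccccc3)C(C)(C)C)OCc1ccc(OC)cc1 | intermediate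
73 | alkenyllithium from 72 | [Li]/C(C)=C\C[C@H](O[Si](C)(C)C(C)(C)C)CCC[C@H](O[Si](C)(C)C(C)(C)C)CCC[C@H](O[Si](C)(C)C(C)(C)C)CCCCCC/C=C\C[C@@H]([C@@H](C)[C@H](O[Si](C)(C)C(C)(C)C)CCCCC[C@@H](C)O[Si](c2ccccc2)(c3ccccc3)C(C)(C)C)OCc1ccc(OC)cc1 | intermediate (not isolated)
74 | alkenylmagnesium bromide from 73 | Br[Mg]/C(C)=C\C[C@H](O[Si](C)(C)C(C)(C)C)CCC[C@H](O[Si](C)(C)C(C)(C)C)CCC[C@H](O[Si](C)(C)C(C)(C)C)CCCCCC/C=C\C[C@@H]([C@@H](C)[C@H](O[Si](C)(C)C(C)(C)C)CCCCC[C@@H](C)O[Si](c2ccccc2)(c3ccccc3)C(C)(C)C)OCc1ccc(OC)cc1 | intermediate (not isolated)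
75 | C1–C50 allylic alcohol (free C19 OH) | COC(=O)/C=C\C(C)=C/C[C@H](O[Si](C)(C)C(C)(C)C)C[C@@H](O[Si](C)(C)C(C)(C)C)C[C@H](O[Si](C)(C)C(C)(C)C)C[C@@H](O[Si](C)(C)C(C)(C)C)C[C@H](O[Si](C)(C)C(C)(C)C)C[C@@H](O[Si](C)(C)C(C)(C)C)[C@@H](C)[C@H](O)/C(C)=C\C[C@H](O[Si](C)(C)C(C)(C)C)CCC[C@H](O[Si](C)(C)C(C)(C)C)CCC[C@H](O[Si](C)(C)C(C)(C)C)CCCCCC/C=C\C[C@@H]([C@@H](C)[C@H](O[Si](C)(C)C(C)(C)C)CCCCC[C@@H](C)O[Si](c2ccccc2)(c3ccccc3)C(C)(C)C)OCc1ccc(OC)cc1 | intermediate
76 | C19 TBS ether of 75 | COC(=O)/C=C\C(C)=C/C[C@H](O[Si](C)(C)C(C)(C)C)C[C@@H](O[Si](C)(C)C(C)(C)C)C[C@H](O[Si](C)(C)C(C)(C)C)C[C@@H](O[Si](C)(C)C(C)(C)C)C[C@H](O[Si](C)(C)C(C)(C)C)C[C@@H](O[Si](C)(C)C(C)(C)C)[C@@H](C)[C@H](O[Si](C)(C)C(C)(C)C)/C(C)=C\C[C@H](O[Si](C)(C)C(C)(C)C)CCC[C@H](O[Si](C)(C)C(C)(C)C)CCC[C@H](O[Si](C)(C)C(C)(C)C)CCCCCC/C=C\C[C@@H]([C@@H](C)[C@H](O[Si](C)(C)C(C)(C)C)CCCCC[C@@H](C)O[Si](c2ccccc2)(c3ccccc3)C(C)(C)C)OCc1ccc(OC)cc1 | intermediate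
77 | C41 alcohol of the C1–C50 methyl ester | COC(=O)/C=C\C(C)=C/C[C@H](O[Si](C)(C)C(C)(C)C)C[C@@H](O[Si](C)(C)C(C)(C)C)C[C@H](O[Si](C)(C)C(C)(C)C)C[C@@H](O[Si](C)(C)C(C)(C)C)C[C@H](O[Si](C)(C)C(C)(C)C)C[C@@H](O[Si](C)(C)C(C)(C)C)[C@@H](C)[C@H](O[Si](C)(C)C(C)(C)C)/C(C)=C\C[C@H](O[Si](C)(C)C(C)(C)C)CCC[C@H](O[Si](C)(C)C(C)(C)C)CCC[C@H](O[Si](C)(C)C(C)(C)C)CCCCCC/C=C\C[C@@H]([C@@H](C)[C@H](O[Si](C)(C)C(C)(C)C)CCCCC[C@@H](C)O[Si](c2ccccc2)(c3ccccc3)C(C)(C)C)O | intermediate
78 | seco acid | OC(=O)/C=C\C(C)=C/C[C@H](O[Si](C)(C)C(C)(C)C)C[C@@H](O[Si](C)(C)C(C)(C)C)C[C@H](O[Si](C)(C)C(C)(C)C)C[C@@H](O[Si](C)(C)C(C)(C)C)C[C@H](O[Si](C)(C)C(C)(C)C)C[C@@H](O[Si](C)(C)C(C)(C)C)[C@@H](C)[C@H](O[Si](C)(C)C(C)(C)C)/C(C)=C\C[C@H](O[Si](C)(C)C(C)(C)C)CCC[C@H](O[Si](C)(C)C(C)(C)C)CCC[C@H](O[Si](C)(C)C(C)(C)C)CCCCCC/C=C\C[C@@H]([C@@H](C)[C@H](O[Si](C)(C)C(C)(C)C)CCCCC[C@@H](C)O[Si](c2ccccc2)(c3ccccc3)C(C)(C)C)O | intermediate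
79 | 2,4,6-trichlorobenzoic mixed anhydride of 78 | O=C(OC(=O)/C=C\C(C)=C/C[C@H](O[Si](C)(C)C(C)(C)C)C[C@@H](O[Si](C)(C)C(C)(C)C)C[C@H](O[Si](C)(C)C(C)(C)C)C[C@@H](O[Si](C)(C)C(C)(C)C)C[C@H](O[Si](C)(C)C(C)(C)C)C[C@@H](O[Si](C)(C)C(C)(C)C)[C@@H](C)[C@H](O[Si](C)(C)C(C)(C)C)/C(C)=C\C[C@H](O[Si](C)(C)C(C)(C)C)CCC[C@H](O[Si](C)(C)C(C)(C)C)CCC[C@H](O[Si](C)(C)C(C)(C)C)CCCCCC/C=C\C[C@@H]([C@@H](C)[C@H](O[Si](C)(C)C(C)(C)C)CCCCC[C@@H](C)O[Si](c2ccccc2)(c3ccccc3)C(C)(C)C)O)c1c(Cl)cc(Cl)cc1Cl | intermediate (not isolated)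
80 | fully silylated macrolactone (eleven TBS ethers, O49 TBDPS) | CC1=C/C[C@H](O[Si](C)(C)C(C)(C)C)C[C@@H](O[Si](C)(C)C(C)(C)C)C[C@H](O[Si](C)(C)C(C)(C)C)C[C@@H](O[Si](C)(C)C(C)(C)C)C[C@H](O[Si](C)(C)C(C)(C)C)C[C@@H](O[Si](C)(C)C(C)(C)C)[C@@H](C)[C@H](O[Si](C)(C)C(C)(C)C)/C(C)=C\C[C@H](O[Si](C)(C)C(C)(C)C)CCC[C@H](O[Si](C)(C)C(C)(C)C)CCC[C@H](O[Si](C)(C)C(C)(C)C)CCCCCC/C=C\C[C@@H]([C@@H](C)[C@H](O[Si](C)(C)C(C)(C)C)CCCCC[C@@H](C)O[Si](c2ccccc2)(c3ccccc3)C(C)(C)C)OC(=O)/C=C\1 | intermediate
81 | target macrolide CNP0392687.2 | CC1=C/C[C@H](O)C[C@@H](O)C[C@H](O)C[C@@H](O)C[C@H](O)C[C@@H](O)[C@@H](C)[C@H](O)/C(C)=C\C[C@H](O)CCC[C@H](O)CCC[C@H](O)CCCCCC/C=C\C[C@@H]([C@@H](C)[C@H](O)CCCCC[C@@H](C)O)OC(=O)/C=C\1 | target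

## Step count and risks

Total: 48 steps. Longest linear sequence: 22 steps (from 38 through steps 21–24, 26–37 and 43–48); the path from 1 and 2 through steps 1–4, 7–11 and 38–48 counts 20 steps.

**Step 7 (key step).** The unbranched aliphatic aldehyde may add slowly, so the diene could hydrolyse first. Part of the reaction could also run through a stepwise Mukaiyama aldol path, which would erode the cis relationship, and facial discrimination could be incomplete. The fallback replaces catalyst control by auxiliary control. It sets out from aldehyde 8: an Evans syn-aldol reaction with (S)-4-benzyl-3-propanoyloxazolidin-2-one (Bu2BOSO2CF3, i-Pr2NEt, CH2Cl2, −78 °C) would give the syn aldol adduct (S)-4-benzyl-3-[(2S,3R,9R)-9-(tert-butyldiphenylsilyloxy)-3-hydroxy-2-methyldecanoyl]oxazolidin-2-one F1. Transamidation (MeNH(OMe)·HCl, AlMe3) would give the N-methoxy-N-methylamide F2, and excess HC≡CMgBr in THF would give the β-hydroxy ynone F3. A 6-endo cyclisation of the hydroxyl onto the ynone (AgOSO2CF3, catalytic, CH2Cl2) comes back to the route at dihydropyranone 15.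

**Step 8.** The addition is reversible, so the product may return to the enone on concentration, and prolonged acid may enolise the new ketone and move the C42 methyl to the more stable trans position.

**Step 9.** The axial C42 methyl lies on the face of equatorial attack, so facial selectivity may be poor. The fallback sets C41 by inversion on a ring without an anomeric substituent. It sets out from enone 15: Luche reduction (NaBH4, CeCl3·7H2O, MeOH, −78 °C) should give the all-cis allylic alcohol F4 by attack anti to the methyl. Mitsunobu reaction with 4-nitrobenzoic acid (PPh3, diisopropyl azodicarboxylate, toluene) would give the inverted ester F5, and methanolysis (K2CO3, MeOH) the allylic alcohol F6. Etherification (NaH, 4-methoxybenzyl chloride) would give the PMB ether F7, and hydration of the enol ether (PPh3·HBr, catalytic, H2O, THF) comes back at lactol 19. This path also bypasses step 8.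

**Step 35.** The α-methyl (Z)-enal may isomerise to the E isomer during its formation or under the olefination conditions, and Z selectivity at C2=C3 may be incomplete for the α-branched enal. The fallback forms C4=C5 by halo-olefination and C3–C4 by cross-coupling, so that no enal is handled. It sets out from aldehyde 53: olefination with the α-iodo ylide 71, generated from 69 through 70 as in step 42, would give the C4–C19 (Z)-alkenyl iodide F8, with iodine cis to C6. Stille coupling (Pd(PPh3)4, zerovalent palladium, CuO2C(2-thienyl), DMF, rt) with methyl (Z)-3-(tributylstannyl)prop-2-enoate F9, made from methyl prop-2-ynoate and Bu3SnH (Et3B, toluene, −78 °C), should proceed with retention at both alkenes and comes back at dienoate 61.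

**Step 43.** Felkin–Anh control may be incomplete for the hindered alkenyl metal, the aldehyde may enolise and epimerise at C18, and the methyl ester may be attacked if addition is slow. The fallback is a ligand-controlled Nozaki–Hiyama–Kishi coupling, which tolerates the ester and is matched with the substrate bias. It sets out from iodide 72 and aldehyde 63 and uses CrCl2 (divalent chromium) bound to a chiral oxazoline–sulfonamide ligand, NiCl2(2,9-dimethyl-1,10-phenanthroline) (catalytic), Mn, Cp2ZrCl2 and LiCl in MeCN at rt. It comes back at alcohol 75 and makes no new compound.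

**Step 47.** The acyl-pyridinium form of the dienoate may isomerise from Z to E by reversible conjugate addition of the catalyst, and oligomers may form if ring closure onto the hindered C41 hydroxyl is slow. The fallback activates the acid without a nucleophilic catalyst. It sets out from seco acid 78, which with ethoxyacetylene and [RuCl2(p-cymene)]2 (catalytic) in toluene would give the 1-ethoxyvinyl ester F10. Acid-catalysed acyl transfer (camphor-10-sulfonic acid, catalytic, toluene, 50 °C, high dilution) comes back at macrolactone 80.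

## Further compounds

F1 | step 7 | (S)-4-benzyl-3-[(2S,3R,9R)-9-(tert-butyldiphenylsilyloxy)-3-hydroxy-2-methyldecanoyl]oxazolidin-2-one | O=C1OC[C@H](Cc2ccccc2)N1C(=O)[C@@H](C)[C@H](O)CCCCC[C@@H](C)O[Si](c1ccccc1)(c1ccccc1)C(C)(C)C
F2 | step 7 | (2S,3R,9R)-9-(tert-butyldiphenylsilyloxy)-3-hydroxy-N-methoxy-N,2-dimethyldecanamide | CON(C)C(=O)[C@@H](C)[C@H](O)CCCCC[C@@H](C)O[Si](c1ccccc1)(c1ccccc1)C(C)(C)C
F3 | step 7 | (4S,5R,11R)-11-(tert-butyldiphenylsilyloxy)-5-hydroxy-4-methyldodec-1-yn-3-one | C#CC(=O)[C@@H](C)[C@H](O)CCCCC[C@@H](C)O[Si](c1ccccc1)(c1ccccc1)C(C)(C)C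
F4 | step 9 | all-cis 2-[(6R)-6-(tert-butyldiphenylsilyloxy)heptyl]-3-methyl-3,4-dihydro-2H-pyran-4-ol (C41 epimer) | O[C@@H]1C=CO[C@H](CCCCC[C@@H](C)O[Si](c2ccccc2)(c3ccccc3)C(C)(C)C)[C@@H]1C
F5 | step 9 | 4-nitrobenzoate of the C41-inverted 3,4-dihydro-2H-pyran-4-ol | O=C(O[C@H]1C=CO[C@H](CCCCC[C@@H](C)O[Si](c2ccccc2)(c3ccccc3)C(C)(C)C)[C@@H]1C)c1ccc(cc1)[N+](=O)[O-]
F6 | step 9 | 2-[(6R)-6-(tert-butyldiphenylsilyloxy)heptyl]-3-methyl-3,4-dihydro-2H-pyran-4-ol with the C41 hydroxyl trans to the methyl | O[C@H]1C=CO[C@H](CCCCC[C@@H](C)O[Si](c2ccccc2)(c3ccccc3)C(C)(C)C)[C@@H]1C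
F7 | step 9 | 4-methoxybenzyl ether of F6 | COc1ccc(CO[C@H]2C=CO[C@H](CCCCC[C@@H](C)O[Si](c3ccccc3)(c4ccccc4)C(C)(C)C)[C@@H]2C)cc1
F8 | step 35 | C4–C19 (Z)-alkenyl iodide (iodine and methyl on C4, O19 TBS) | I/C(C)=C\C[C@H](O[Si](C)(C)C(C)(C)C)C[C@@H](O[Si](C)(C)C(C)(C)C)C[C@H](O[Si](C)(C)C(C)(C)C)C[C@@H](O[Si](C)(C)C(C)(C)C)C[C@H](O[Si](C)(C)C(C)(C)C)C[C@@H](O[Si](C)(C)C(C)(C)C)[C@@H](C)CO[Si](C)(C)C(C)(C)C
F9 | step 35 | methyl (Z)-3-(tributylstannyl)prop-2-enoate | COC(=O)/C=C\[Sn](CCCC)(CCCC)CCCC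
F0 | step 43 | none | none
F10 | step 47 | 1-ethoxyvinyl ester of seco acid 78 | C=C(OCC)OC(=O)/C=C\C(C)=C/C[C@H](O[Si](C)(C)C(C)(C)C)C[C@@H](O[Si](C)(C)C(C)(C)C)C[C@H](O[Si](C)(C)C(C)(C)C)C[C@@H](O[Si](C)(C)C(C)(C)C)C[C@H](O[Si](C)(C)C(C)(C)C)C[C@@H](O[Si](C)(C)C(C)(C)C)[C@@H](C)[C@H](O[Si](C)(C)C(C)(C)C)/C(C)=C\C[C@H](O[Si](C)(C)C(C)(C)C)CCC[C@H](O[Si](C)(C)C(C)(C)C)CCC[C@H](O[Si](C)(C)C(C)(C)C)CCCCCC/C=C\C[C@@H]([C@@H](C)[C@H](O[Si](C)(C)C(C)(C)C)CCCCC[C@@H](C)O[Si](c2ccccc2)(c3ccccc3)C(C)(C)C)O
A1 | alternative 1 | mixed diisopropylsilylene acetal joining O19 of the C5–C20 isopropenyl carbinol and O23 of the C21–C38 homoallylic alcohol | COc1ccc(COCC[C@H](O[Si](CC)(CC)CC)C[C@@H](O[Si](CC)(CC)CC)C[C@H](O[Si](CC)(CC)CC)C[C@@H](O[Si](CC)(CC)CC)C[C@H](O[Si](CC)(CC)CC)C[C@@H](O[Si](CC)(CC)CC)[C@@H](C)[C@@H](C(C)=C)O[Si](C(C)C)(C(C)C)O[C@@H](CC=C)CCC[C@H](O[Si](CC)(CC)CC)CCC[C@H](O[Si](CC)(CC)CC)CCCCCCCOC(=O)C(C)(C)C)cc1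
A2 | alternative 1 | C5–C38 fragment with the (20Z)-alkene inside the eight-membered dioxasilacyclooctene | COc1ccc(COCC[C@H](O[Si](CC)(CC)CC)C[C@@H](O[Si](CC)(CC)CC)C[C@H](O[Si](CC)(CC)CC)C[C@@H](O[Si](CC)(CC)CC)C[C@H](O[Si](CC)(CC)CC)C[C@@H](O[Si](CC)(CC)CC)[C@@H](C)[C@H](O2)/C(C)=C\C[C@@H](CCC[C@H](O[Si](CC)(CC)CC)CCC[C@H](O[Si](CC)(CC)CC)CCCCCCCOC(=O)C(C)(C)C)O[Si]2(C(C)C)C(C)C)cc1
A3 | alternative 2 | eight-membered (2Z,4Z)-dienolide on O7 carrying the chain with free C41 hydroxyl, other hydroxyls as triethylsilyl ethers | CC1=C/C[C@H](OC(=O)/C=C\1)C[C@@H](O[Si](CC)(CC)CC)C[C@H](O[Si](CC)(CC)CC)C[C@@H](O[Si](CC)(CC)CC)C[C@H](O[Si](CC)(CC)CC)C[C@@H](O[Si](CC)(CC)CC)[C@@H](C)[C@H](O[Si](CC)(CC)CC)/C(C)=C\C[C@H](O[Si](CC)(CC)CC)CCC[C@H](O[Si](CC)(CC)CC)CCC[C@H](O[Si](CC)(CC)CC)CCCCCC/C=C\C[C@@H]([C@@H](C)[C@H](O[Si](CC)(CC)CC)CCCCC[C@@H](C)O[Si](CC)(CC)CC)O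
A4 | alternative 2 | 42-membered lactone with free C7 hydroxyl, other hydroxyls as triethylsilyl ethers | CC1=C/C[C@H](O)C[C@@H](O[Si](CC)(CC)CC)C[C@H](O[Si](CC)(CC)CC)C[C@@H](O[Si](CC)(CC)CC)C[C@H](O[Si](CC)(CC)CC)C[C@@H](O[Si](CC)(CC)CC)[C@@H](C)[C@H](O[Si](CC)(CC)CC)/C(C)=C\C[C@H](O[Si](CC)(CC)CC)CCC[C@H](O[Si](CC)(CC)CC)CCC[C@H](O[Si](CC)(CC)CC)CCCCCC/C=C\C[C@@H]([C@@H](C)[C@H](O[Si](CC)(CC)CC)CCCCC[C@@H](C)O[Si](CC)(CC)CC)OC(=O)/C=C\1
A5 | alternative 3 | C9–C15 diol, anti-3,5-bis(tert-butyldimethylsilyloxy)heptane-1,7-diol | OCC[C@H](O[Si](C)(C)C(C)(C)C)C[C@@H](O[Si](C)(C)C(C)(C)C)CCO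
A6 | alternative 3 | C2-symmetric bis-homoallylic diol spanning C7–C17 | C=CC[C@@H](O)C[C@H](O[Si](C)(C)C(C)(C)C)C[C@@H](O[Si](C)(C)C(C)(C)C)C[C@H](O)CC=C
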